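**Retrosynthetic overview**

1. The target is cut at one bond of its C–CH2–C bridge: the bond between the bridging CH2 and C8 of the 2H-chromene ring. The bridging carbon enters the key step as the 6-methyl group of the dimethylcyclohexadienone (filicinic) ring, not as formaldehyde.
2. That methyl carbon and the single free aromatic C8–H of the chromene are both latent nucleophiles. They are joined by an oxidative dehydrogenative C(sp3)–H/C(sp2)–H coupling through an exo-methylene triketone, so neither homodimer can form.
3. Both halves come from one intermediate, isobutyrylphloroglucinol 3, made from phloroglucinol and isobutyryl chloride.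
4. Ring order: the benzene rings are bought as phloroglucinol. The filicinic ring arises by dearomatising triple C-methylation of 3. The pyran ring is closed by Knoevenagel condensation/oxa-6π electrocyclisation of 3 with prenal. The key step closes no ring; it joins the two ring systems.

Key step: step 4

Remark on stereochemistry: the target SMILES holds no stereocentre and no stereogenic double bond (the chromene alkene is ring-fixed cis). The compound is achiral, so the "single enantiomer" is the compound itself. The enol form drawn is one of several tautomers in fast exchange.

**Step 1**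
Reactants: 1 phloroglucinol; 2 isobutyryl chloride
Product: 3 isobutyrylphloroglucinol [2-methyl-1-(2,4,6-trihydroxyphenyl)propan-1-one]
Conditions: AlCl3 (4 equiv), PhNO2/CH2Cl2, rt → 60 °C; then ice/aq. HCl
Reagents that add atoms: none
Why: Friedel–Crafts acylation of the electron-rich triol with one equivalent of acyl chloride should stop at the mono-ketone, because the chelated aryl ketone deactivates the ring towards a second acylation.

**Step 2**
Reactants: 3 isobutyrylphloroglucinol
Product: 6 norflavesone [3,5-dihydroxy-4,4,6-trimethyl-2-(2-methylpropanoyl)cyclohexa-2,5-dien-1-one], via 3-methyl-isobutyrylphloroglucinol 4 (not isolated), via isobutyrylfilicinic acid 5 (not isolated)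
Conditions: NaOMe (3.3 equiv), MeI (3.1 equiv), MeOH, 0 °C → rt; then aq. HCl
Reagents that add atoms: iodomethane, CI
Why: Iterative C-methylation of the phloroglucinol polyanion (alkylative dearomatisation) should place two methyl groups on one ring carbon and the third on the only remaining ring C–H, whereas a fourth would have to build a second quaternary centre on a hindered, less nucleophilic triketone anion, so three equivalents should stop mainly at 6.

**Step 3**
Reactants: 3 isobutyrylphloroglucinol; 7 3-methylbut-2-enal (prenal)
Product: 9 1-(5,7-dihydroxy-2,2-dimethyl-2H-chromen-6-yl)-2-methylpropan-1-one, via o-quinone methide dienone 8 (not isolated)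
Conditions: 7 (1.1 equiv), ethylenediammonium diacetate (10 mol %), PhMe, reflux
Reagents that add atoms: none
Why: Amine-catalysed Knoevenagel-type condensation at a free ring carbon gives dienone 8, which closes by oxa-6π electrocyclisation; the para oxygen is the most acidic one and is not held in the acyl chelate, so it should drive the dehydration and become the ring oxygen, making the 6-acyl chromene 9 the expected main isomer, separable from the 8-acyl isomer by chromatography.

**Step 4**
Reactants: 6 norflavesone; 9 1-(5,7-dihydroxy-2,2-dimethyl-2H-chromen-6-yl)-2-methylpropan-1-one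
Product: 11 target CNP0318758.0 [6-{[5,7-dihydroxy-2,2-dimethyl-6-(2-methylpropanoyl)-2H-chromen-8-yl]methyl}-3,5-dihydroxy-4,4-dimethyl-2-(2-methylpropanoyl)cyclohexa-2,5-dien-1-one], via exo-methylene triketone 10 (not isolated)
Conditions: 6 (1.0 equiv, added slowly), 9 (1.2 equiv), Ag2O (1.1 equiv), TEMPO (20 mol %), THF, 0 °C → rt, dark
Reagents that add atoms: none
Why: Proposed new method: Ag2O/TEMPO should oxidise the silver enolate of the acidic triketone 6 (one-electron oxidation to the C6 radical, TEMPO capture or H-abstraction at the 6-methyl group, loss of TEMPO-H, which Ag2O returns to TEMPO) to the exo-methylene triketone 10, and the C8–H of 9 should add to it in a Friedel–Crafts-type Michael addition, followed by rearomatisation and enolisation to 11. The closest known reaction types are the TEMPO/Ag2O dehydrogenation of C-methyl acylfilicinic acids to such methides, which have been trapped by alkenes in hetero-Diels–Alder reactions, and the Michael addition of acylphloroglucinols to alkylidene β-triketones made by Knoevenagel condensation; new here is their union in one dehydrogenative C–H/C–H coupling. No ring is closed and no stereocentre is formed. The step needs cross-selectivity, which is secured because the one-carbon unit is already bound to the filicinic ring and 9 can act only as the nucleophile through its single unsubstituted ring carbon. It also needs chemoselectivity of the oxidant, expected because the enol of 6 is far more acidic and more easily oxidised than the acyl-deactivated, meta-oxygenated phenol 9, which cannot form a quinone. C-arylation should outrun hetero-Diels–Alder addition of 10 to the chromene C3=C4 bond, and over-oxidation of 11 at its bridging CH2 is limited by one equivalent of Ag2O, slow addition of 6 and a slight excess of 9.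

**Compound list**

1 | phloroglucinol (benzene-1,3,5-triol) | Oc1cc(O)cc(O)c1 | starting material
2 | isobutyryl chloride (2-methylpropanoyl chloride) | CC(C)C(Cl)=O | starting material
3 | isobutyrylphloroglucinol [2-methyl-1-(2,4,6-trihydroxyphenyl)propan-1-one] | CC(C)C(=O)c1c(O)cc(O)cc1O | intermediate
4 | 3-methyl-isobutyrylphloroglucinol [2-methyl-1-(2,4,6-trihydroxy-3-methylphenyl)propan-1-one] | CC(C)C(=O)c1c(O)cc(O)c(C)c1O | intermediate
5 | isobutyrylfilicinic acid [3,5-dihydroxy-4,4-dimethyl-2-(2-methylpropanoyl)cyclohexa-2,5-dien-1-one] | CC(C)C(=O)C1=C(O)C(C)(C)C(O)=CC1=O | intermediate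
6 | norflavesone [3,5-dihydroxy-4,4,6-trimethyl-2-(2-methylpropanoyl)cyclohexa-2,5-dien-1-one] | CC(C)C(=O)C1=C(O)C(C)(C)C(O)=C(C)C1=O | intermediate
7 | 3-methylbut-2-enal (prenal) | CC(C)=CC=O | starting material
8 | 3,5-dihydroxy-4-(2-methylpropanoyl)-6-(3-methylbut-2-en-1-ylidene)cyclohexa-2,4-dien-1-one | CC(C)C(=O)C1=C(O)C(=CC=C(C)C)C(=O)C=C1O | intermediate
9 | 1-(5,7-dihydroxy-2,2-dimethyl-2H-chromen-6-yl)-2-methylpropan-1-one | CC(C)C(=O)c1c(O)cc2OC(C)(C)C=Cc2c1O | intermediate
10 | 5-hydroxy-4,4-dimethyl-2-methylidene-6-(2-methylpropanoyl)cyclohex-5-ene-1,3-dione | CC(C)C(=O)C1=C(O)C(C)(C)C(=O)C(=C)C1=O | intermediate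
11 | CNP0318758.0 [6-{[5,7-dihydroxy-2,2-dimethyl-6-(2-methylpropanoyl)-2H-chromen-8-yl]methyl}-3,5-dihydroxy-4,4-dimethyl-2-(2-methylpropanoyl)cyclohexa-2,5-dien-1-one] | CC(C)C(=O)C1=C(O)C(C)(C)C(O)=C(Cc2c(O)c(C(=O)C(C)C)c(O)c3c2OC(C)(C)C=C3)C1=O | target

**Totals**

Total step count: 4
Longest linear sequence: 3 steps (step 1, then step 2 or step 3, then step 4)

**Steps most likely to fail**

Step 4 (Proposed new method). The oxidation may spread to the phenolic partner or to the doubly activated bridging CH2 of the product, and the methide may self-condense before it is arylated. The fallback uses known chemistry; it sets out from 3 and comes back at 11. 3 is C-methylated with only two equivalents of MeI (NaOMe, MeOH) and the reaction is stopped at isobutyrylfilicinic acid 5, which is isolated. A Mannich reaction of 5 with aqueous formaldehyde and dimethylamine (EtOH, rt) at its only free ring carbon gives 6-[(dimethylamino)methyl]-3,5-dihydroxy-4,4-dimethyl-2-(2-methylpropanoyl)cyclohexa-2,5-dien-1-one F1. Heating F1 with 9 (dioxane, 80–100 °C) expels dimethylamine, forms the same methide 10 without any oxidant, and C8 of 9 adds to it to give 11.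

Step 2. The methylation level may spread statistically (stopping at two methyl groups or running on to four), and O-methylation may compete. The fallback sets out from 2 and comes back at 6. Commercial 2-methylphloroglucinol (2-methylbenzene-1,3,5-triol) F2 is acylated with 2 under the conditions of step 1 to give 4, now isolated with its first C-methyl group already in place. 4 is then treated with two equivalents of MeI (NaOMe, MeOH). Whichever ring carbon reacts first, both paths converge on 6, and only two alkylation events have to be controlled.

Step 3. The pyran ring may close through the ortho oxygen instead of the para oxygen, and a second annulation may occur at the other free ring carbon. The fallback sets out from 3 and comes back at 9. The most acidic, non-chelated 4-OH of 3 is O-alkylated with 3-chloro-3-methylbut-1-yne (CC(C)(Cl)C#C; K2CO3, KI, cat. CuI, acetone, 50 °C) to give 1-{2,6-dihydroxy-4-[(2-methylbut-3-yn-2-yl)oxy]phenyl}-2-methylpropan-1-one F3. Au(I)-catalysed 6-endo-dig hydroarylation of F3 (Ph3PAuNTf2, CH2Cl2, rt; PtCl4 as alternative) closes the pyran ring onto either of the two equivalent ortho carbons with the O–CMe2 bond left intact. The ring oxygen of 9 is then by construction the oxygen para to the acyl group, and only one pyran ring can form.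

**Further compounds**

F1 | step 4 | 6-[(dimethylamino)methyl]-3,5-dihydroxy-4,4-dimethyl-2-(2-methylpropanoyl)cyclohexa-2,5-dien-1-one | CC(C)C(=O)C1=C(O)C(C)(C)C(O)=C(CN(C)C)C1=O
F2 | step 2 | 2-methylphloroglucinol (2-methylbenzene-1,3,5-triol) | Cc1c(O)cc(O)cc1O
F3 | step 3 | 1-{2,6-dihydroxy-4-[(2-methylbut-3-yn-2-yl)oxy]phenyl}-2-methylpropan-1-one | CC(C)C(=O)c1c(O)cc(OC(C)(C)C#C)cc1O
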